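**Retrosynthetic overview**
- The acid comes from its methyl ester. The ester is cut at the C5–side-chain bond: a B-alkyl Suzuki–Miyaura coupling joins a 5-bromo-3,6-dihydro-2H-pyran, which already carries the stereocentre and the acrylate, to a homofarnesyl borane made from (2E,6E)-farnesol.
- The bromodihydropyran is not closed as a six-membered ring. Its C5 is removed retrosynthetically as a one-carbon unit (:CBr2), which leaves a five-membered (S)-2-substituted 2,3-dihydrofuran. Forward: cyclopropanation, strain-release ring expansion, hydride capture, all in one flask.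
- Enabling feature: in the pyran ring, O1–C6H2–C5(chain)=C4H is a 2-substituted allyl unit next to the ring oxygen. This unit corresponds to the O1-stabilised 2-bromoallyl cation released by a gem-dibromocyclopropane fused to the O1–C=C enol ether of a dihydrofuran. C2 and C3 are spectators.
- The dihydrofuran comes from an enantioselective Heck alkenylation of 2,3-dihydrofuran with the enol triflate of methyl pyruvate. This step sets C2 and brings in the acrylate.
- Order of rings: five-membered O-ring (purchased), then a transient three-membered ring, then the six-membered O-ring.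

Key step: step 3

Assumption: the stereocentre of the target is read as 2S. The sense of induction known for aryl and cycloalkenyl triflates ((R)-BINAP gives 2R) is taken to hold for the pyruvate-derived triflate, so (S)-BINAP is specified. PhHgCBr3 and (2E,6E)-farnesol are taken as purchasable.

Step 1
Reactants: 1 methyl pyruvate
Product: 2 methyl 2-{[(trifluoromethyl)sulfonyl]oxy}prop-2-enoate
Conditions: Tf2O (1.1 equiv), 2,6-di-tert-butyl-4-methylpyridine (1.2 equiv), CH2Cl2, −78 °C → rt
Reagents that add atoms: triflic anhydride, O=S(=O)(C(F)(F)F)OS(=O)(=O)C(F)(F)F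
Why: Enol triflate formation by O-sulfonylation of the enol of an α-keto ester with a hindered non-nucleophilic base; only one position can enolise, so a single 1,1-disubstituted alkenyl triflate should form.

Step 2
Reactants: 2 methyl 2-{[(trifluoromethyl)sulfonyl]oxy}prop-2-enoate; 3 2,3-dihydrofuran (5 equiv)
Product: 4 methyl 2-[(2S)-2,3-dihydrofuran-2-yl]prop-2-enoate
Conditions: Pd(OAc)2 (3 mol %), (S)-BINAP (6 mol %), 1,8-bis(dimethylamino)naphthalene (2 equiv), toluene, 40 °C
Reagents that add atoms: none
Why: Enantioselective intermolecular Heck alkenylation by the cationic pathway, in which the alkenylpalladium species adds syn across the enol ether with C–C bond formation next to oxygen and a β-hydride elimination/re-addition sequence walks the double bond to the far side of the ring; C2 is set by enantioface selection of the (S)-BINAP-bound divalent palladium and is not scrambled, because its hydrogen lies anti to palladium.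

Step 3
Reactants: 4 methyl 2-[(2S)-2,3-dihydrofuran-2-yl]prop-2-enoate
Product: 7 methyl 2-[(2S)-5-bromo-3,6-dihydro-2H-pyran-2-yl]prop-2-enoate, via dibromocyclopropane 5 (not isolated), via allylic dibromide 6 (not isolated)
Conditions: PhHgCBr3 (1.3 equiv), BHT (cat.), toluene, 80 °C; cool, filter off PhHgBr under Ar; Et3SiH (3 equiv), ZnBr2 (20 mol %), −40 → 0 °C
Reagents that add atoms: phenyl(tribromomethyl)mercury, BrC(Br)(Br)[Hg]c1ccccc1
Why: PhHgCBr3 releases singlet :CBr2 without any base, and this electrophilic carbene adds in a concerted [2+1] cheletropic step to the electron-rich enol-ether bond C4=C5 of 4; at 80 °C the strained adduct 5 loses its endo bromide while the ring-fusion bond C1–C5 opens in an orbital-symmetry-allowed disrotatory 2π electrocyclic process pushed by the lone pair of the ring oxygen, so the carbene carbon ends up between the two former alkene carbons and the five-membered ring becomes the six-membered 2-bromoallyl oxocarbenium ion, stored as dibromide 6 until ZnBr2 re-ionises it and Et3SiH delivers hydride to C6. The closest known reaction types are the dihalocarbene ring expansion of cyclic enol ethers (2,3-dihydrofuran to 5-halo-3,6-dihydro-2H-pyrans, glycals to oxepines) and the silane reduction of allylic oxocarbenium ions as in reductive Ferrier chemistry. The only ring that is closed is the three-membered one (suprafacial cis addition, either face), whereas the pyran is not closed at all but arises by cleavage of the zero-atom bridge of the bicycle, driven by release of cyclopropane strain and by oxocarbenium formation. No new stereocentre survives, since C1 and C5 of 5 and C6 of 6 end as sp2 or CH2 carbons, so the facial selectivity of the carbene addition does not matter, and C2 takes no part in any bond change and keeps its S configuration. The step needs chemoselectivity for the enol ether over the acrylate, which is secured by the electron-poor character of the acrylate toward an electrophilic carbene and by the absence of the CBr3 anion that would add in conjugate fashion; this is also why the polyene chain, whose trisubstituted alkenes would compete, is attached only afterwards. It also needs hydride capture at C6 and not at the vinylogous C4, which follows from the concentration of positive charge next to oxygen, and the retained exo bromine sits exactly on C5, where the chain has to go.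

Step 4
Reactants: 8 (2E,6E)-farnesol
Product: 9 (2E,6E)-farnesal
Conditions: TEMPO (10 mol %), PhI(OAc)2 (1.1 equiv), CH2Cl2, 0 °C → rt
Reagents that add atoms: none
Why: Oxoammonium (TEMPO) oxidation of a primary allylic alcohol stops at the enal under nearly neutral conditions and should leave the 2E geometry and the remote alkenes untouched.

Step 5
Reactants: 9 (2E,6E)-farnesal
Product: 10 (3E,7E)-4,8,12-trimethyltrideca-1,3,7,11-tetraene
Conditions: MePPh3Br, n-BuLi, THF, 0 °C; then 9, −78 °C → rt
Reagents that add atoms: methyltriphenylphosphonium bromide, C[P+](c1ccccc1)(c1ccccc1)c1ccccc1.[Br-]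
Why: Wittig methylenation with the non-stabilised ylide turns the enal into the terminal 1,3-diene without touching the existing E double bonds.

Step 6
Reactants: 10 (3E,7E)-4,8,12-trimethyltrideca-1,3,7,11-tetraene; 7 methyl 2-[(2S)-5-bromo-3,6-dihydro-2H-pyran-2-yl]prop-2-enoate
Product: 12 methyl 2-{(2S)-5-[(3E,7E)-4,8,12-trimethyltrideca-3,7,11-trien-1-yl]-3,6-dihydro-2H-pyran-2-yl}prop-2-enoate, via homofarnesyl borane 11 (not isolated)
Conditions: 10, 9-BBN-H (1.05 equiv), THF, 0 °C → rt; then aq. Cs2CO3, 7, PdCl2(dppf) (5 mol %), AsPh3 (5 mol %), DMF/THF/H2O, rt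
Reagents that add atoms: 9-borabicyclo[3.3.1]nonane, B1C2CCCC1CCC2 (its boron fragment is carried only in 11)
Why: Bulky 9-BBN should hydroborate only the monosubstituted alkene in the anti-Markovnikov sense, and the resulting homoallylic B-alkyl borane then undergoes B-alkyl Suzuki–Miyaura coupling after oxidative addition of zerovalent palladium into the C5–Br bond, which fixes the chain on C5 without moving the ring alkene or touching C2.

Step 7
Reactants: 12 methyl 2-{(2S)-5-[(3E,7E)-4,8,12-trimethyltrideca-3,7,11-trien-1-yl]-3,6-dihydro-2H-pyran-2-yl}prop-2-enoate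
Product: 13 2-{(2S)-5-[(3E,7E)-4,8,12-trimethyltrideca-3,7,11-trien-1-yl]-3,6-dihydro-2H-pyran-2-yl}prop-2-enoic acid (CNP0171598.1)
Conditions: LiOH (3 equiv), THF/H2O, 0 °C → rt; then 1 M HCl to pH 3–4, 0 °C
Reagents that add atoms: lithium hydroxide, [Li+].[OH-]
Why: Saponification by acyl–oxygen cleavage of the methyl ester; the C2–H is only cross-conjugated to the ester and so not acidified, which keeps the S configuration, and the brief cold acidification spares the polyene.

**Compound list**
1 | methyl pyruvate | CC(=O)C(=O)OC | starting material
2 | methyl 2-{[(trifluoromethyl)sulfonyl]oxy}prop-2-enoate | C=C(OS(=O)(=O)C(F)(F)F)C(=O)OC | intermediate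
3 | 2,3-dihydrofuran | C1=COCC1 | starting material
4 | methyl 2-[(2S)-2,3-dihydrofuran-2-yl]prop-2-enoate | C=C(C(=O)OC)[C@@H]1CC=CO1 | intermediate
5 | methyl 2-[(1S,3S,5R)-6,6-dibromo-2-oxabicyclo[3.1.0]hexan-3-yl]prop-2-enoate (anti adduct drawn; the syn adduct converges on the same product) | C=C(C(=O)OC)[C@@H]1C[C@@H]2[C@H](O1)C2(Br)Br | intermediate (not isolated)
6 | methyl 2-[(2S)-5,6-dibromo-3,6-dihydro-2H-pyran-2-yl]prop-2-enoate (labile C6 epimers) | C=C(C(=O)OC)[C@@H]1CC=C(Br)C(Br)O1 | intermediate (not isolated)
7 | methyl 2-[(2S)-5-bromo-3,6-dihydro-2H-pyran-2-yl]prop-2-enoate | C=C(C(=O)OC)[C@@H]1CC=C(Br)CO1 | intermediate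
8 | (2E,6E)-farnesol | OC/C=C(\C)CC/C=C(\C)CCC=C(C)C | starting material
9 | (2E,6E)-farnesal | O=C/C=C(\C)CC/C=C(\C)CCC=C(C)C | intermediate
10 | (3E,7E)-4,8,12-trimethyltrideca-1,3,7,11-tetraene | C=C/C=C(\C)CC/C=C(\C)CCC=C(C)C | intermediate
11 | 9-[(3E,7E)-4,8,12-trimethyltrideca-3,7,11-trien-1-yl]-9-borabicyclo[3.3.1]nonane | B1(CC/C=C(\C)CC/C=C(\C)CCC=C(C)C)C2CCCC1CCC2 | intermediate (not isolated)
12 | methyl 2-{(2S)-5-[(3E,7E)-4,8,12-trimethyltrideca-3,7,11-trien-1-yl]-3,6-dihydro-2H-pyran-2-yl}prop-2-enoate | C=C(C(=O)OC)[C@@H]1CC=C(CC/C=C(\C)CC/C=C(\C)CCC=C(C)C)CO1 | intermediate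
13 | 2-{(2S)-5-[(3E,7E)-4,8,12-trimethyltrideca-3,7,11-trien-1-yl]-3,6-dihydro-2H-pyran-2-yl}prop-2-enoic acid | C=C(C(=O)O)[C@@H]1CC=C(CC/C=C(\C)CC/C=C(\C)CCC=C(C)C)CO1 | target

Total step count: 7. Longest linear sequence: 5 (steps 1, 2, 3, 6, 7). The side-chain branch (steps 4 and 5) joins at step 6.

**Steps most likely to fail**

Step 3. Four processes could erode this step:
- The labile α-bromo ether may lose HBr before hydride transfer, and the resulting 2H-pyran would then unravel electrocyclically.
- The acrylate may oligomerise at 80 °C.
- Part of the hydride may be delivered to the vinylogous position C4.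
- The silane stage may suffer from residual mercury salts.

The fallback sets out from 4 and returns at 7. It intercepts the cation with oxygen instead of hydride and moves the C–H bond formation into a separate operation. After the same carbene transfer, the toluene solution of 6 is run into MeOH/Et3N at −20 °C. This should give the chromatographically stable mixed acetal methyl 2-[(2S)-5-bromo-6-methoxy-3,6-dihydro-2H-pyran-2-yl]prop-2-enoate F2. The purified acetal is then deoxygenated at C6 by ionic reduction (Et3SiH, BF3·OEt2, CH2Cl2, −78 °C) to give 7.

Step 2. Four processes could erode this step: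
- Incomplete migration of the double bond would give mixtures of ring-alkene isomers.
- The enantioselectivity may drop with the small, electron-poor alkenyl group.
- A second alkenylation of the product is possible.
- The triflate may oligomerise.

The fallback sets out from 2 and 3 and returns at 4. It separates C–C bond formation from alkene migration. A Heck coupling with Pd2(dba)3 and the tert-butyl-PHOX ligand (the antipode that gives 2S, expected to be R), iPr2NEt, THF, 50 °C, releases the alkene directly after the first β-hydride elimination. This should give methyl 2-[(2S)-2,5-dihydrofuran-2-yl]prop-2-enoate F1. A separate allyl-ether-to-enol-ether isomerisation with RuHCl(CO)(PPh3)3 (cat.), toluene, 70 °C, then moves the double bond toward the unhindered C5H2 side to give 4.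

Step 6. Three processes could erode this step:
- Site selectivity of the hydroboration within the conjugated diene may be imperfect.
- Slow transmetalation would allow protodeboronation or β-hydride elimination.
- Residual borane may attack the acrylate.

The fallback sets out from 10 and returns at 12. It passes through purifiable intermediates and a different organometal:
- Borane 11 is oxidised (NaOH, H2O2) to (3E,7E)-4,8,12-trimethyltrideca-3,7,11-trien-1-ol F3.
- An Appel reaction (I2, PPh3, imidazole, CH2Cl2) converts it into (3E,7E)-1-iodo-4,8,12-trimethyltrideca-3,7,11-triene F4.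
- Zinc insertion (Zn dust, LiCl, THF) gives [(3E,7E)-4,8,12-trimethyltrideca-3,7,11-trien-1-yl]zinc iodide F5.
- Negishi coupling with 7 (PdCl2(dppf), THF, rt) gives 12.

**Further compounds**
F1 | step 2 | methyl 2-[(2S)-2,5-dihydrofuran-2-yl]prop-2-enoate | C=C(C(=O)OC)[C@@H]1C=CCO1
F2 | step 3 | methyl 2-[(2S)-5-bromo-6-methoxy-3,6-dihydro-2H-pyran-2-yl]prop-2-enoate (C6 epimers) | C=C(C(=O)OC)[C@@H]1CC=C(Br)C(OC)O1
F3 | step 6 | (3E,7E)-4,8,12-trimethyltrideca-3,7,11-trien-1-ol | OCC/C=C(\C)CC/C=C(\C)CCC=C(C)C
F4 | step 6 | (3E,7E)-1-iodo-4,8,12-trimethyltrideca-3,7,11-triene | ICC/C=C(\C)CC/C=C(\C)CCC=C(C)C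
F5 | step 6 | [(3E,7E)-4,8,12-trimethyltrideca-3,7,11-trien-1-yl]zinc iodide | I[Zn]CC/C=C(\C)CC/C=C(\C)CCC=C(C)C
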